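The runs come from a simulation with constants of no real substance; noise was put on by code.

**Too little partner.** This flask cannot turn over both its starting material and its second substrate if, as we assume, both consume partner: the 1.00 equiv of partner faces two claimants, and their joint claim is larger, with 1.00 equiv of second substrate beside the starting material.

in all of them: free catalyst 0.052 mol%; temperature 25 °C

| run | starting material | partner | second substrate | remark | time |
|---|---|---|---|---|---|
| autumn | 0.17 M | 1 equiv | 1 equiv | the very flask that is asked about, followed so far |  |
| summer | 0.34 M | 1 equiv | 1 equiv | run made earlier |  |
| flask | 0.17 M | 1.00 equiv | 1.00 equiv |  | 2.0 d |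

| run | time / h | target / % | starting material / % |
|---|---|---|---|
| autumn | 6.00 | 67.7 | 31.0 |
| autumn | 12.0 | 72.8 | 26.8 |
| autumn | 15.0 | 74.2 | 23.4 |
| autumn | 20.0 | 73.1 | 25.0 |
| autumn | 30.0 | 74.7 | 24.9 |
| autumn | 40.0 | 75.5 | 25.3 |
| summer | 0.833 | 64.1 | 35.7 |
| summer | 1.33 | 69.2 | 30.2 |
| summer | 2.00 | 76.1 | 26.0 |
| summer | 3.00 | 75.4 | 24.6 |
| summer | 4.00 | 77.5 | 23.2 |
| summer | 6.00 | 77.4 | 22.7 |
| summer | 10.0 | 77.1 | 25.2 |

(scatter of a reading: 1 percentage point)

- west: change nothing and wait 50 h more
- east: at 2.0 d add free catalyst, 100% of the amount charged, then wait 50 h
- south-west: at 2.0 d take out 90% of the target then present, then wait 50 h
- north-east: at 2.0 d raise the temperature by 20 K, then wait 50 h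
- south-east: at 2.0 d add partner, 100% of the amount charged, then wait 50 h

- what is taken out of target is counted as made
- the earlier runs do not show what temperature does; that part of a forecast is a guess
- additions bring no volume worth counting

1. target, in percent of the starting material first charged, at 2.0 d
2. which option adds most target ("none" when 2 percentage points or less is all one gets) (west / east / south-west / north-east / south-east / none)
3. target present, with what was taken out counted in, in percent of the starting material first charged, after south-west
4. target present, with what was taken out counted in, in percent of the starting material first charged, after north-east

**Two extremes.** If partner cannot tell the claimants apart, the symmetric case, target stops at 50.0%. If partner serves starting material first, target stops at 100 percent. The last autumn reading of target, 75.5%, stands above the first figure and below the second, so the real flask lies between.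

**Partner share.** We mark its place by the partner share, the plateau target per partner charged, here the mean of the last three autumn readings: 74.4%. We expect this share to move little with concentration, since we take both claimants to go through the same free catalyst. The summer run, at twice the concentration, levels at 77.3%, higher by 2.9 percentage points. This gap exceeds the scatter of 1 point per reading, and it hints that the autumn flask stopped short of the end of its partner, perhaps with its free catalyst failing first. So we commit to 74.4% for now, and to extra free catalyst as the best option, with a gain near 2.9 points.

**The forecast.** It gives 75% (range 74% to 76.5%), names south-east as best, and gives 86.5% after south-west and 75% after north-east, from its “best reading is a concentration-independent equilibrium”. We part from it on the best option.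

**The result.** The flask gives 74.1%, and the best option is east, with 5.5 points gained. South-east gains 0.059 points, while south-west and north-east stay at 74.1% and 74.1%.

    starting material + partner + free catalyst → free catalyst + target (k = 15.0 /M²/s, Ea = 44.0 kJ/mol)
    free catalyst → spent catalyst (k = 4.50 × 10⁻⁵ /s, Ea = 106 kJ/mol)
    2 second substrate → self-condensation product (k = 6.40 × 10⁻⁴ /M/s, Ea = 77.0 kJ/mol)
    second substrate + partner + free catalyst → free catalyst + second product (k = 4.50 /M²/s, Ea = 39.0 kJ/mol)
    (constants at 25 °C)

**Share again.** At 48.0 h this flask's target stands near the share of 74.4%, with free catalyst down to 0.0420% of its charge and partner still at 8.19% of its own charge. A neighbouring flask, charged with 0.250 equiv of partner, should by the same share give 18.6%. It gives 20.8%, and in that neighbour partner, the limiting reagent, is down to 0.996% of its own charge while starting material stands at 79.2% of its charge.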